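At late times the amber flask holds 0% of its L, the limiting reagent, while E still reads 9.7%. That late remnant of E is what the two new flasks are asked about.

| flask | L | G | temperature | remark | time |
|---|---|---|---|---|---|
| amber | 0.055 M | 10 µM | 25 °C | run made earlier |  |
| larch | 0.050 M | 10 µM | 25 °C |  | 15 h |
| maple | 0.015 M | 5.0 µM | 25 °C |  | 30 h |

amber run (percent of the L charged)

| time / h | E / % | L / % |
|---|---|---|
| 0.417 | 8.6 | 68.2 |
| 0.667 | 10.5 | 47.4 |
| 1.00 | 12.7 | 26.1 |
| 2.00 | 12.9 | 3.2 |
| 3.00 | 10.9 | 0.8 |
| 5.00 | 9.7 | 0 |

(scatter of a reading: 0.3 percentage points)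

- a species is counted by the L in it: one Z counts as two
- on the list of suspects stand: G -> D; L + G -> E + G; L + E -> Z; E + G <-> Q + G
- no earlier run changes the charge of G; that part of a forecast is a guess

1. which one finishes higher in amount of E, in percent of the L charged ("neither" within 2 percentage points) (larch / maple / neither)
2. amount of E at the end, in percent of the L charged, larch
3. amount of E at the end, in percent of the L charged, maple

While L lasts, L + G makes E and L + E consumes it. If both steps are first order in L, L cancels, and the level of E follows G. In percent of the L charged, it then follows the charge ratio ρ = G/L. Amber gives the factor: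

Y = 9.7% / (10 µM / 0.055 M) = 534

This Y, the late fraction of E divided by the charge ratio, forecasts larch and maple:

larch: 10.7%; maple: 17.8%

But amber's E was still falling at its last reading, so that reading may not be late enough. The fall per hour shrinks between the last two intervals, which gives a relaxation time:

τ = 1.25 h

The fall left after the last reading is then 0.3 percentage points, about one scatter, but this estimate comes from differences of scattered readings, so the objection stays open and Y may stand high.

If this fall is E + G ⇌ Q + G, τ stretches to 2.49 h in maple, which is shorter than its 30 h. Larch's τ is likewise shorter than its 15 h. Two more doubts stay: no earlier run changes G, and one run cannot test the cancelling of L.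

The forecast also says maple, but lower: 9.5% for larch and 16% for maple, “uncertain because the G lifetime is unknown”.

The flasks end at 9.22% in larch and 14.1% in maple, so maple finishes higher.

    G → D (k = 1.10 × 10⁻⁴ min⁻¹, Ea = 184 kJ mol⁻¹)
    L + G → E + G, rate k2*[L]*[G]/(1 + ([L]/Km2) + ([L]/Ksi2)^2) (0.230 M, 46.0 mM, k = 2200 M⁻¹ min⁻¹, Ea = 46.0 kJ mol⁻¹)
    L + E → Z (k = 1.90 M⁻¹ min⁻¹, Ea = 64.0 kJ mol⁻¹)
    E + G ⇌ Q + G, rate k4*[G]*[E] forward; the back reaction follows from the equilibrium constant (K = 1.50, k = 730 M⁻¹ min⁻¹, Ea = 41.0 kJ mol⁻¹, ΔH = −59.0 kJ mol⁻¹)
    (constants at 25 °C)

Reckoned on these ends, Y falls to 461 for larch and 423 for maple. Amber, left to larch's time, stands at 8.50%, below its last reading, and that gives Y = 468. Maple's gap to larch comes from its smaller charge of L: a flask with maple's G and time but larch's L ends at 5.38%, against 14.1% in maple. Amber's Y times that flask's ratio gives 5.33%, and the flask stands at 5.38%.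

All runs are simulated from invented constants; the scatter is artificial.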